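**Retrosynthetic overview**
1. The strategy rests on the C1–C2 bond, which joins the α-carbon of the C8 bridging ketone (the allyl-bearing quaternary bridgehead C1) to the β-carbon of the C2=C3 methyl enol ether. Both carbons are donors (C8 and C3 are 1,4-related), so the bond is cut as an oxidative coupling of a silyl enol ether with a methyl enol ether that closes ring C1–C2–C3–C4–C5–C8 onto a finished cyclopentanone (C8, C1, C7, C6, C5).
2. The target follows from the bicyclic C3 dimethyl ketal/C4 silyl ether by loss of methanol toward C2 and buffered desilylation.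
3. The cyclisation substrate is a tetrasubstituted silyl enol ether (C1=C8) with a 2-methoxyallyl silyl ether chain on C5. It comes from 2-allyl-4-arylcyclopent-2-enone by α′-aldol with 2-methoxyacrolein (sets C5, C4), O-silylation, and methyl cuprate addition with silyl trapping (sets C7).
4. The enone comes from (R)-4-silyloxycyclopent-2-enone by aryl conjugate addition anti to the silyloxy group, silanol elimination, α-iodination and Stille allylation; the one purchased stereocentre becomes C6 and relays all others.
5. Ring order: the cyclopentane ring is bought and carried through; the six-membered ring is closed last and completes the bicyclo[3.2.1]octan-8-one.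

Key step: step 10

Remark: the bicycle is numbered C1 (allyl-bearing bridgehead), C2=C3 (methoxy), C4 (carbinol), C5 (bridgehead CH), C6 (aryl), C7 (methyl), C8 (ketone), and these numbers are used for the same carbons in the monocyclic precursors. It is assumed that silyl ether 1 is bought in high enantiomeric purity.

**Step 1**
Reactants: 1 (R)-4-(tert-butyldimethylsilyloxy)cyclopent-2-en-1-one; 2 4-bromo-1,2-dimethoxybenzene
Product: 4 (3S,4R)-4-(tert-butyldimethylsilyloxy)-3-(3,4-dimethoxyphenyl)cyclopentan-1-one (aryl and silyloxy trans), via aryl Grignard reagent 3 (not isolated)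
Conditions: 2, Mg, THF, 40 °C; then CuBr·SMe2 (10 mol %), 1, THF, −78 °C; sat. aq NH4Cl, −78 °C
Reagents that add atoms: none
Why: Copper-catalysed conjugate addition of the aryl Grignard reagent should deliver the aryl group to the β-carbon on the face opposite the bulky γ-silyloxy group, setting the future C6 centre, while the cold quench keeps the enolate from equilibrating toward early silanolate loss and double addition.

**Step 2**
Reactants: 4
Product: 5 (R)-4-(3,4-dimethoxyphenyl)cyclopent-2-en-1-one
Conditions: DBU, CH2Cl2, −20 → 0 °C; pH 7 buffer
Reagents that add atoms: none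
Why: E1cB β-elimination of the silyloxy group from the β-silyloxy ketone transposes the enone and leaves the aryl-bearing carbon as the only stereocentre, the low temperature and short contact time being chosen to avoid γ-deprotonation at this benzylic, allylic position.

**Step 3**
Reactants: 5
Product: 6 (R)-4-(3,4-dimethoxyphenyl)-2-iodocyclopent-2-en-1-one
Conditions: I2, pyridine/CH2Cl2, 0 °C → rt; aq Na2S2O3
Reagents that add atoms: iodine ([I][I])
Why: α-Iodination of a cyclic enone by conjugate addition of pyridine, iodination of the enolate and loss of pyridine (a Baylis–Hillman-type addition–elimination) should functionalise only the α-carbon and leave the γ stereocentre untouched.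

**Step 4**
Reactants: 6; 7 allyltributylstannane
Product: 8 (R)-2-allyl-4-(3,4-dimethoxyphenyl)cyclopent-2-en-1-one
Conditions: Pd2(dba)3 (2.5 mol %), AsPh3 (10 mol %), CuI (10 mol %), NMP, rt → 40 °C
Reagents that add atoms: none
Why: Stille coupling of the α-iodoenone with the allylstannane under base-free zerovalent-palladium catalysis should attach the allyl group to the future C1 at a temperature low enough to prevent migration of the allyl double bond or epimerisation.

**Step 5**
Reactants: 9 1,1,2-trimethoxyethane
Product: 10 methoxyacetaldehyde (taken on as a concentrated aqueous solution)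
Conditions: Amberlyst-15 (H+ form), H2O, 50 °C; filter, distil off MeOH
Reagents that add atoms: water (O)
Why: Acid-catalysed acetal hydrolysis, driven by excess water and removal of methanol, should free the aldehyde.

**Step 6**
Reactants: 10
Product: 11 2-methoxyacrolein (2-methoxyprop-2-enal)
Conditions: 37% aq CH2O, pyrrolidine (10 mol %), EtCO2H (10 mol %), i-PrOH/H2O, 45 °C; extract (CH2Cl2), distil over hydroquinone, use at once
Reagents that add atoms: formaldehyde (C=O)
Why: Amine-catalysed Mannich condensation with formaldehyde followed by loss of the amine (α-methylenation of an aldehyde) should install the methylene group at the only enolisable carbon.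

**Step 7**
Reactants: 8; 11
Product: 13 (4S,5S)-2-allyl-4-(3,4-dimethoxyphenyl)-5-[(1R)-1-hydroxy-2-methoxyprop-2-en-1-yl]cyclopent-2-en-1-one, via lithium cross-conjugated enolate 12 (not isolated)
Conditions: LiN(i-Pr)2, THF, −78 °C; then 11, −78 °C, 15 min; AcOH/THF, −78 °C
Reagents that add atoms: none
Why: Kinetic deprotonation of the α′-methylene gives the cross-conjugated lithium enolate, which should add 1,2 to the enal (aldol addition) on the ring face opposite the adjacent aryl group, setting C5 trans to C6, while the chair Zimmerman–Traxler transition state of the ring-locked E-enolate with the 1-methoxyvinyl group equatorial sets the carbinol carbon C4 in the anti sense.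

**Step 8**
Reactants: 13
Product: 14 (4S,5S)-2-allyl-5-[(1R)-1-(tert-butyldimethylsilyloxy)-2-methoxyprop-2-en-1-yl]-4-(3,4-dimethoxyphenyl)cyclopent-2-en-1-one
Conditions: TBSOTf, 2,6-lutidine, CH2Cl2, −78 °C
Reagents that add atoms: tert-butyldimethylsilyl triflate (CC(C)(C)[Si](C)(C)OS(=O)(=O)C(F)(F)F)
Why: O-silylation of the secondary alcohol with a silyl triflate and a hindered pyridine base is fast at −78 °C, which should forestall retro-aldol cleavage and spare the acid-labile enol ether without touching any stereocentre.

**Step 9**
Reactants: 14
Product: 15 {[(3S,4S,5S)-2-allyl-5-[(1R)-1-(tert-butyldimethylsilyloxy)-2-methoxyprop-2-en-1-yl]-4-(3,4-dimethoxyphenyl)-3-methylcyclopent-1-en-1-yl]oxy}trimethylsilane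
Conditions: Me2CuLi (from CuI, 2 MeLi), TMSCl, Et3N, THF, −78 °C; cold pH 7 buffer/pentane, used directly
Reagents that add atoms: lithium dimethylcuprate Me2CuLi, made in the flask from methyllithium and CuI ([Li+].C[Cu-]C); chlorotrimethylsilane (C[Si](C)(C)Cl)
Why: Chlorosilane-accelerated cuprate conjugate addition should place the methyl group on the β-carbon C7 from the face opposite the adjacent C6 aryl group, and O-silylation of the enolate as it forms gives the tetrasubstituted silyl enol ether C1=C8 regiospecifically with C5 untouched.

**Step 10**
Reactants: 15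
Product: 16 (1S,4R,5S,6S,7S)-1-allyl-4-(tert-butyldimethylsilyloxy)-6-(3,4-dimethoxyphenyl)-3,3-dimethoxy-7-methylbicyclo[3.2.1]octan-8-one
Conditions: reticulated vitreous carbon anode, Pt cathode, undivided cell, constant current, LiClO4 (0.1 M), 2,6-lutidine, MeOH/CH2Cl2 (1:4), 0 °C, 2.1 F/mol
Reagents that add atoms: methanol (CO)
Why: Anodic one-electron oxidation of the tetrasubstituted silyl enol ether, expected to be the most electron-rich π system of 15, gives a radical cation that is electrophilic at C1; the CH2 terminus C2 of the tethered methyl enol ether attacks it, a second electron is removed, the oxocarbenium ion at C3 is captured by methanol and the trimethylsilyl group leaves as Me3SiOMe, which gives the C8 ketone and the C3 dimethyl ketal. The closest known reaction type is the intramolecular anodic olefin coupling of a silyl enol ether radical cation with a tethered electron-rich alkene in lutidine-buffered methanol, together with the (NH4)2Ce(NO3)6-mediated coupling of silyl enol ethers with vinyl ethers to 4-oxo acetals, which joins the same pair of carbons (ketone α-carbon and enol ether β-carbon). The one ring closed is the six-membered ring C1–C2–C3–C4–C5–C8, formed 6-endo with respect to both the enol ether C2=C3 and the silyl enol ether C1=C8, and it completes the bicyclo[3.2.1]octan-8-one across the α and α′ carbons of the cyclopentanone. The only new stereocentre, quaternary C1, is fixed by the C5–C4 tether: the chain sits on the ring face opposite the C6 aryl group and can bond only to that face of C1, so the allyl group ends on the other face, and the C4 silyloxy group can take the equatorial position of the forming chair. The step needs oxidation at the silyl enol ether rather than at the dimethoxyphenyl ring, the methyl enol ether or the allyl group, and bonding at C2 rather than C3; the first should follow from the lower oxidation potential of a fully substituted silyl enol ether (with intramolecular electron transfer correcting oxidation elsewhere), the second from the polarity of the enol ether, since attack through C2 puts the charge on the methoxy-bearing C3 whereas attack through C3 would give a strained bicyclo[2.2.1] ring and an unstabilised primary centre. The product ketone is flanked by a quaternary carbon and a bridgehead CH, so it cannot enolise and should be inert to the base and to further oxidation once the charge is limited to about two faradays per mole.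

**Step 11**
Reactants: 16
Product: 17 (1R,4R,5S,6S,7S)-1-allyl-4-(tert-butyldimethylsilyloxy)-6-(3,4-dimethoxyphenyl)-3-methoxy-7-methylbicyclo[3.2.1]oct-2-en-8-one
Conditions: TMSOTf, i-Pr2NEt, CH2Cl2, −20 °C → rt
Reagents that add atoms: none
Why: The silyl triflate ionises one ketal methoxy group to the C3 oxocarbenium ion and the hindered amine removes a proton from the C2 methylene, which is less hindered and more electron-rich than the silyloxy-bearing C4 methine, so the enol ether should form toward C2 (ketal-to-enol-ether elimination) while the non-enolisable C8 ketone stays inert.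

**Step 12**
Reactants: 17
Product: 18 (1R,4R,5S,6S,7S)-1-allyl-6-(3,4-dimethoxyphenyl)-4-hydroxy-3-methoxy-7-methylbicyclo[3.2.1]oct-2-en-8-one (target)
Conditions: TBAF, AcOH (1:1), THF, 0 °C → rt
Reagents that add atoms: none
Why: Fluoride buffered with acetic acid should cleave the secondary silyl ether near neutral pH, which spares the acid-labile methyl enol ether and avoids base-induced retro-aldol cleavage of the β-hydroxy ketone, with no stereocentre touched.

**Compound list**
1 | (R)-4-(tert-butyldimethylsilyloxy)cyclopent-2-en-1-one | O=C1C=C[C@H](O[Si](C)(C)C(C)(C)C)C1 | starting material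
2 | 4-bromo-1,2-dimethoxybenzene | COc1ccc(Br)cc1OC | starting material
3 | (3,4-dimethoxyphenyl)magnesium bromide | COc1ccc([Mg]Br)cc1OC | intermediate
4 | (3S,4R)-4-(tert-butyldimethylsilyloxy)-3-(3,4-dimethoxyphenyl)cyclopentan-1-one | O=C1C[C@@H](c2ccc(OC)c(OC)c2)[C@H](O[Si](C)(C)C(C)(C)C)C1 | intermediate
5 | (R)-4-(3,4-dimethoxyphenyl)cyclopent-2-en-1-one | O=C1C[C@@H](c2ccc(OC)c(OC)c2)C=C1 | intermediate
6 | (R)-4-(3,4-dimethoxyphenyl)-2-iodocyclopent-2-en-1-one | O=C1C[C@@H](c2ccc(OC)c(OC)c2)C=C1I | intermediate
7 | allyltributylstannane | C=CC[Sn](CCCC)(CCCC)CCCC | starting material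
8 | (R)-2-allyl-4-(3,4-dimethoxyphenyl)cyclopent-2-en-1-one | C=CCC1=C[C@H](c2ccc(OC)c(OC)c2)CC1=O | intermediate
9 | 1,1,2-trimethoxyethane | COCC(OC)OC | starting material
10 | methoxyacetaldehyde | COCC=O | intermediate
11 | 2-methoxyacrolein | C=C(OC)C=O | intermediate
12 | lithium 5-allyl-3-(3,4-dimethoxyphenyl)cyclopenta-1,4-dien-1-olate (α′-enolate of 8, aryl-bearing centre unchanged) | C=CCC1=C[C@H](c2ccc(OC)c(OC)c2)C=C1O[Li] | intermediate
13 | (4S,5S)-2-allyl-4-(3,4-dimethoxyphenyl)-5-[(1R)-1-hydroxy-2-methoxyprop-2-en-1-yl]cyclopent-2-en-1-one | C=CCC1=C[C@H](c2ccc(OC)c(OC)c2)[C@@H]([C@@H](O)C(OC)=C)C1=O | intermediate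
14 | (4S,5S)-2-allyl-5-[(1R)-1-(tert-butyldimethylsilyloxy)-2-methoxyprop-2-en-1-yl]-4-(3,4-dimethoxyphenyl)cyclopent-2-en-1-one | C=CCC1=C[C@H](c2ccc(OC)c(OC)c2)[C@@H]([C@@H](O[Si](C)(C)C(C)(C)C)C(OC)=C)C1=O | intermediate
15 | {[(3S,4S,5S)-2-allyl-5-[(1R)-1-(tert-butyldimethylsilyloxy)-2-methoxyprop-2-en-1-yl]-4-(3,4-dimethoxyphenyl)-3-methylcyclopent-1-en-1-yl]oxy}trimethylsilane | C=CCC1=C(O[Si](C)(C)C)[C@H]([C@@H](O[Si](C)(C)C(C)(C)C)C(OC)=C)[C@@H](c2ccc(OC)c(OC)c2)[C@@H]1C | intermediate
16 | (1S,4R,5S,6S,7S)-1-allyl-4-(tert-butyldimethylsilyloxy)-6-(3,4-dimethoxyphenyl)-3,3-dimethoxy-7-methylbicyclo[3.2.1]octan-8-one | C=CC[C@@]12CC(OC)(OC)[C@H](O[Si](C)(C)C(C)(C)C)[C@@H](C1=O)[C@@H](c1ccc(OC)c(OC)c1)[C@@H]2C | intermediate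
17 | (1R,4R,5S,6S,7S)-1-allyl-4-(tert-butyldimethylsilyloxy)-6-(3,4-dimethoxyphenyl)-3-methoxy-7-methylbicyclo[3.2.1]oct-2-en-8-one | C=CC[C@@]12C=C(OC)[C@H](O[Si](C)(C)C(C)(C)C)[C@@H](C1=O)[C@@H](c1ccc(OC)c(OC)c1)[C@@H]2C | intermediate
18 | (1R,4R,5S,6S,7S)-1-allyl-6-(3,4-dimethoxyphenyl)-4-hydroxy-3-methoxy-7-methylbicyclo[3.2.1]oct-2-en-8-one | C=CC[C@@]12C=C(OC)[C@H](O)[C@@H](C1=O)[C@@H](c1ccc(OC)c(OC)c1)[C@@H]2C | target

**Step count and risks**
Total steps: 12. Longest linear sequence: 10 steps (steps 1–4 and 7–12, from 1 and 2); the aldehyde branch (steps 5 and 6) joins at step 7.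

Steps most likely to fail:

1. Step 10 (anodic ring closure). Oxidation could occur at the dimethoxyphenyl ring or the methyl enol ether instead of the silyl enol ether. The trimethylsilyl group could be lost by methanolysis before oxidation. Methanol could capture the radical cation faster than the ring closes. The fallback sets out from 15 and returns at 16, and replaces the anode by a redox-neutral radical–polar crossover. Treatment of 15 with MeLi (THF, 0 °C) would give the regiodefined lithium enolate F1. Bromination of F1 with NBS at −78 °C, where an enolate far outpaces the methyl enol ether, would give the tertiary α-bromo ketone F2 (both C1 epimers serve). Visible-light photoredox catalysis (fac-Ir(ppy)3, 2,6-lutidine, MeOH/MeCN, blue light) would cleave the C–Br bond reductively. The electrophilic α-keto radical at C1 should add 6-endo to the CH2 terminus of the enol ether; the α-methoxy radical at C3 is then oxidised to the oxocarbenium ion and captured by methanol to give 16.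

2. Step 7 (aldol). The anti/syn control at the carbinol carbon may be weak. Deprotonation could compete at the benzylic γ-position, which would erode the C6 configuration. The 2-alkoxy enal could polymerise or undergo conjugate addition, and the lithium aldolate could revert. The fallback sets out from 8 and returns at 13, and abandons strong-base enolate chemistry. Soft enolisation of 8 with Cy2BCl and Et3N (Et2O, −78 → 0 °C) would give the dicyclohexylboron enolate F3. Addition of 11 at −78 °C and oxidative work-up (H2O2, pH 7 buffer, MeOH, 0 °C) would give 13. The short B–O bonds tighten the chair transition state, so the ring-locked E-enolate should give the anti adduct, and the boron aldolate does not revert.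

3. Step 11 (ketal to enol ether). The proton could be lost from C4 instead of C2, which gives the wrong enol ether. The silyl triflate could also ionise the allylic silyl ether of the product. The fallback sets out from 16 and returns at 17, and builds the enol ether by enolate O-alkylation. Mild hydrolysis of the ketal (PPTS, wet acetone, rt) would give the 3,8-dione F4. Kinetic deprotonation with KN(SiMe3)2 (THF/DMPU, −78 °C) should occur at the C2 methylene, since the silyloxy-bearing C4–H is kinetically less acidic and the C8 ketone cannot enolise. O-Methylation of the potassium enolate with MeOTf would give 17.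

**Further compounds**
F1 | step 10 | lithium enolate of the 2-allyl-3-methyl-4-aryl-5-(silyloxy-methoxyallyl)cyclopentanone (C1=C8 enolate, ring centres as in 15) | C=CCC1=C(O[Li])[C@H]([C@@H](O[Si](C)(C)C(C)(C)C)C(OC)=C)[C@@H](c2ccc(OC)c(OC)c2)[C@@H]1C
F2 | step 10 | 2-allyl-2-bromo-5-[(1R)-1-(tert-butyldimethylsilyloxy)-2-methoxyprop-2-en-1-yl]-4-(3,4-dimethoxyphenyl)-3-methylcyclopentan-1-one (ring CH centres as in 15, both epimers at the bromine-bearing carbon) | C=CCC1(Br)C(=O)[C@H]([C@@H](O[Si](C)(C)C(C)(C)C)C(OC)=C)[C@@H](c2ccc(OC)c(OC)c2)[C@@H]1C
F3 | step 7 | dicyclohexylboron α′-enolate of 8 | C=CCC1=C[C@H](c2ccc(OC)c(OC)c2)C=C1OB(C1CCCCC1)C1CCCCC1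
F4 | step 11 | (1S,4R,5S,6S,7S)-1-allyl-4-(tert-butyldimethylsilyloxy)-6-(3,4-dimethoxyphenyl)-7-methylbicyclo[3.2.1]octane-3,8-dione | C=CC[C@@]12CC(=O)[C@H](O[Si](C)(C)C(C)(C)C)[C@@H](C1=O)[C@@H](c1ccc(OC)c(OC)c1)[C@@H]2C
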